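**Plan**

- Retrosynthesis: ring A is opened at O25–C13 (oxidative oxa-Michael) and the tetrahydrofuran at O6–C7. C11–C13 and C14–C26 of the bicyclo[2.2.2]octene are then cut together (alkyne Diels–Alder), leaving a silylene-bridged cyclohexadiene and a chiral ynone.
- The diene is traced back through Si–O (silylene), C7–C26 (Claisen), C9–C7 (thioester to ethyl ketone), C4–C5 (auxiliary alkylation) and C2–C11 (Mukaiyama–Michael on an alkylidene Meldrum's acid).
- Forward ring order: cyclohexane-1,3-dione, six-membered dioxasiline, bicyclo[2.2.2]octadiene (both carbocycles at once), tetrahydrofuran, ring A last.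
- Enabling feature: bridgeheads C11 and C26 are both bonded to the C13=C14 double bond that carries ring A (O25, C13, C14, C15, C17, C18). O6 on C5 and O27 on C26 are 1,3-related, so one silicon atom can tie them into the diene.
- Stereochemistry: C4 from alkylation on (4S)-4-benzyloxazolidinone; C18 from ethyl (3S)-3-hydroxy-3-phenylpropanoate; C11 and C26 from addition anti to the C5 arm of C4; C7 by inversion under attack of the tethered O6.

Key step: step 14

Remark: atom labels C1–O27 are those of the target SMILES and are used for all intermediates. The carbon that becomes C11 is carried as a mixture of epimers until step 10 makes it planar, which has no consequence. C9 is carried as a thioester through the alkylation because an ethyl ketone would itself be enolised and alkylated under the titanium conditions.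

**Step 1**
Reactants: 1 S-ethyl propanethioate
Product: 3 1-(ethylsulfanyl)-1-[(trimethylsilyl)oxy]prop-1-ene, via lithium thioester enolate 2 (not isolated)
Conditions: LiN(iPr)2, THF, −78 °C; then Me3SiCl, −78 °C → rt
Reagents that add atoms: chlorotrimethylsilane, C[Si](C)(C)Cl
Why: Kinetic enolisation of the thioester and O-silylation give the silyl ketene thioacetal (enol silane formation); its double-bond geometry is irrelevant because the carbon becomes the epimeric C11.

**Step 2**
Reactants: 3 1-(ethylsulfanyl)-1-[(trimethylsilyl)oxy]prop-1-ene; 4 2,2-dimethyl-5-(propan-2-ylidene)-1,3-dioxane-4,6-dione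
Product: 5 S-ethyl 3-(2,2-dimethyl-4,6-dioxo-1,3-dioxan-5-yl)-2,3-dimethylbutanethioate
Conditions: TiCl4 (1.0 equiv), CH2Cl2, −78 °C; aq. HCl work-up
Reagents that add atoms: none
Why: Mukaiyama–Michael addition: the TiCl4-chelated alkylidene Meldrum's acid should accept the silyl ketene acetal at its fully substituted β-carbon, forming C2–C11 and the quaternary C2 without a basic enolate that could deprotonate the γ-methyl groups.

**Step 3**
Reactants: 5 S-ethyl 3-(2,2-dimethyl-4,6-dioxo-1,3-dioxan-5-yl)-2,3-dimethylbutanethioate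
Product: 6 5-(ethylsulfanyl)-3,3,4-trimethyl-5-oxopentanoic acid
Conditions: DMF/H2O (10:1), 100 °C
Reagents that add atoms: water, O
Why: Hydrolytic opening of the Meldrum's acid and thermal decarboxylation of the malonic acid give the monoacid, and the neutral medium should leave the hindered thioester intact.

**Step 4**
Reactants: 6 5-(ethylsulfanyl)-3,3,4-trimethyl-5-oxopentanoic acid; 7 (4S)-4-benzyl-1,3-oxazolidin-2-one
Product: 9 (4S)-4-benzyl-3-[5-(ethylsulfanyl)-3,3,4-trimethyl-5-oxopentanoyl]-1,3-oxazolidin-2-one, via mixed pivalic anhydride 8 (not isolated)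
Conditions: Me3CCOCl, Et3N, THF, −20 °C; then 7, LiCl, −20 °C → rt
Reagents that add atoms: none
Why: N-Acylation of the oxazolidinone through the mixed anhydride (Evans auxiliary attachment) occurs at the less hindered of the two anhydride carbonyls.

**Step 5**
Reactants: 9 (4S)-4-benzyl-3-[5-(ethylsulfanyl)-3,3,4-trimethyl-5-oxopentanoyl]-1,3-oxazolidin-2-one
Product: 11 (4S)-4-benzyl-3-[(2R)-2-[(benzyloxy)methyl]-5-(ethylsulfanyl)-3,3,4-trimethyl-5-oxopentanoyl]-1,3-oxazolidin-2-one, via chlorotitanium enolate 10 (not isolated)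
Conditions: TiCl4, iPr2NEt, CH2Cl2, 0 °C; then BnOCH2Cl, 0 °C
Reagents that add atoms: benzyl chloromethyl ether, ClCOCc1ccccc1
Why: Evans asymmetric alkylation: the chelated (Z)-titanium enolate is attacked by the oxocarbenium-like electrophile on the face opposite the benzyl group of the (S)-auxiliary, setting C4 as R, while the thioester, whose only α-hydrogen is tertiary and next to a quaternary carbon, should not be alkylated.

**Step 6**
Reactants: 11 (4S)-4-benzyl-3-[(2R)-2-[(benzyloxy)methyl]-5-(ethylsulfanyl)-3,3,4-trimethyl-5-oxopentanoyl]-1,3-oxazolidin-2-one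
Product: 12 (4S)-4-benzyl-3-[(2R)-2-[(benzyloxy)methyl]-3,3,4-trimethyl-5-oxoheptanoyl]-1,3-oxazolidin-2-one
Conditions: EtZnI, PdCl2(PPh3)2 (5 mol%), toluene/THF, rt
Reagents that add atoms: ethylzinc iodide, CC[Zn]I
Why: Fukuyama coupling: zerovalent palladium inserts into the acyl–sulfur bond and takes ethyl from zinc, delivering the ethyl ketone (C7, C8) without touching the imide, the benzyl ether or C4.

**Step 7**
Reactants: 12 (4S)-4-benzyl-3-[(2R)-2-[(benzyloxy)methyl]-3,3,4-trimethyl-5-oxoheptanoyl]-1,3-oxazolidin-2-one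
Product: 13 (6R)-6-[(benzyloxy)methyl]-2,4,5,5-tetramethylcyclohexane-1,3-dione
Conditions: LiN(SiMe3)2 (2.2 equiv), THF, −78 → 0 °C; aq. NH4Cl
Reagents that add atoms: none
Why: Intramolecular Claisen (Dieckmann-type) condensation: the kinetic enolate at the ketone CH2 (C7) attacks the imide carbonyl C26 in a 6-exo-trig closure and expels the oxazolidinone, the product being held as its dione enolate while allylic strain shields the C4 hydrogen of the imide from deprotonation.

**Step 8**
Reactants: 13 (6R)-6-[(benzyloxy)methyl]-2,4,5,5-tetramethylcyclohexane-1,3-dione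
Product: 14 (6R)-6-(hydroxymethyl)-2,4,5,5-tetramethylcyclohexane-1,3-dione
Conditions: H2 (1 atm), Pd/C, EtOAc, rt
Reagents that add atoms: none
Why: Hydrogenolysis of the benzyl ether; the enolised dione should not be reduced under these conditions.

**Step 9**
Reactants: 14 (6R)-6-(hydroxymethyl)-2,4,5,5-tetramethylcyclohexane-1,3-dione
Product: 15 (4aR)-2,2-di-tert-butyl-5,5,6,8-tetramethyl-4a,5,6,7-tetrahydro-4H-1,3,2-benzodioxasilin-7-one
Conditions: tBu2Si(OSO2CF3)2, 2,6-lutidine, CH2Cl2, 0 °C → rt
Reagents that add atoms: di-tert-butylsilyl bis(trifluoromethanesulfonate), CC(C)(C)[Si](OS(=O)(=O)C(F)(F)F)(OS(=O)(=O)C(F)(F)F)C(C)(C)C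
Why: Silylene protection: the reagent silylates the primary hydroxyl and then the only enol oxygen within reach (O27 on C26), closing a six-membered dioxasiline and fixing the enone as C26=C7–C9=O.

**Step 10**
Reactants: 15 (4aR)-2,2-di-tert-butyl-5,5,6,8-tetramethyl-4a,5,6,7-tetrahydro-4H-1,3,2-benzodioxasilin-7-one
Product: 17 (4aR)-2,2-di-tert-butyl-5,5,6,8-tetramethyl-7-[(trimethylsilyl)oxy]-4a,5-dihydro-4H-1,3,2-benzodioxasiline, via lithium dienolate 16 (not isolated)
Conditions: LiN(iPr)2, THF, −78 °C; then Me3SiCl, −78 → 0 °C; non-aqueous work-up (pentane filtration)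
Reagents that add atoms: chlorotrimethylsilane, C[Si](C)(C)Cl
Why: Kinetic α′-deprotonation of the vinylogous ester at C11 (Stork–Danheiser type) and O-silylation give the cross-conjugated 1,3-dioxygenated diene, the γ-hydrogen at C4 being left in place under kinetic control.

**Step 11**
Reactants: 18 ethyl (3S)-3-hydroxy-3-phenylpropanoate
Product: 19 ethyl (3S)-3-[(tert-butyldimethylsilyl)oxy]-3-phenylpropanoate
Conditions: tBuMe2SiCl, imidazole, DMF, rt
Reagents that add atoms: tert-butyldimethylsilyl chloride, CC(C)(C)[Si](C)(C)Cl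
Why: Imidazole-promoted silylation of the secondary benzylic alcohol (silyl ether protection).

**Step 12**
Reactants: 19 ethyl (3S)-3-[(tert-butyldimethylsilyl)oxy]-3-phenylpropanoate
Product: 20 (3S)-3-[(tert-butyldimethylsilyl)oxy]-N-methoxy-N-methyl-3-phenylpropanamide
Conditions: MeNHOMe·HCl, iPrMgCl, THF, −20 → 0 °C
Reagents that add atoms: N,O-dimethylhydroxylamine hydrochloride, CNOC.Cl
Why: Weinreb amide formation from the ester with the magnesium amide made in the flask; the stereocentre is not enolisable.

**Step 13**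
Reactants: 20 (3S)-3-[(tert-butyldimethylsilyl)oxy]-N-methoxy-N-methyl-3-phenylpropanamide
Product: 21 (5S)-5-[(tert-butyldimethylsilyl)oxy]-5-phenylpent-1-yn-3-one
Conditions: HC≡CMgBr, THF, 0 °C; aq. NH4Cl
Reagents that add atoms: ethynylmagnesium bromide, C#C[Mg]Br
Why: Weinreb ketone synthesis: the chelated tetrahedral adduct collapses only on work-up, so the terminal ynone forms without over-addition.

**Step 14**
Reactants: 17 (4aR)-2,2-di-tert-butyl-5,5,6,8-tetramethyl-7-[(trimethylsilyl)oxy]-4a,5-dihydro-4H-1,3,2-benzodioxasiline; 21 (5S)-5-[(tert-butyldimethylsilyl)oxy]-5-phenylpent-1-yn-3-one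
Product: 22 silylene-bridged bicyclo[2.2.2]octa-2,5-diene adduct (4R,11S,18S,26S): bridgeheads C11 (methyl) and C26 (O27), bridges C7(Me)=C9(OSiMe3), C13H=C14 and C2(Me)2–C4H, O6–Si(tBu)2–O27 spanning C5 and C26 with C5 syn to the C7=C9 bridge, and the (3S)-3-[(tert-butyldimethylsilyl)oxy]-3-phenylpropanoyl group on C14
Conditions: Me2AlCl (1.1 equiv), CH2Cl2, −78 → −40 °C; aq. NaHCO3
Reagents that add atoms: none
Why: This is a normal-demand, concerted but asynchronous [4+2] cycloaddition of a cyclic 1,3-dioxygenated diene with a Lewis-acid-bound ynone, closest in type to additions of 2-silyloxycyclohexa-1,3-dienes to acetylenic ketones that give bicyclo[2.2.2]octadienes. The largest HOMO coefficient lies on C11 (β to the C9 silyl enol ether and vinylogous to O27) and the largest LUMO coefficient on the free terminus C13 of the complexed ynone, so C11–C13 leads and the acyl-bearing C14 ends on oxygenated C26. One suprafacial addition across C11 and C26 closes both six-membered rings that share the new C13=C14 bond (C11–C13–C14–C26–C7–C9 and C11–C13–C14–C26–C4–C2). The two new stereocentres C11 and C26 are set together by the diene face that is attacked, and C4 controls it: the C5 methylene and the di-tert-butylsilylene ring it carries cover one face, so the ynone should add anti to C5. The needed orientation is secured by the 1,3-dioxygenation pattern, which the silylene enforces by holding the enol ether at C26, and the low temperature should prevent cycloreversion with loss of the C2–C4 bridge.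

**Step 15**
Reactants: 22 silylene-bridged bicyclo[2.2.2]octa-2,5-diene adduct
Product: 23 C7-bromo C9-ketone (4R,7R,11S,18S,26R): the adduct with C9 as ketone and C7 bearing methyl and bromine, bromine on the face toward the C13=C14 bridge (anti to C5/O6), silylene and silyl ether retained
Conditions: N-bromosuccinimide, NaHCO3, THF, −78 → 0 °C
Reagents that add atoms: N-bromosuccinimide, O=C1CCC(=O)N1Br
Why: Electrophilic α-bromination of the regiodefined silyl enol ether; the reagent should approach C7 from the open face toward the C13=C14 bridge, away from the C5 arm, the silylene and the C2 methyl, and only this enol ether is nucleophilic, so the C17 methylene is not touched.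

**Step 16**
Reactants: 23 C7-bromo C9-ketone
Product: 24 bromo triol (4R,7R,11S,18S,26R): 23 with free O6–H on C5, free O27–H on C26 and free C18–OH
Conditions: HF·pyridine, pyridine, THF, 0 °C → rt
Reagents that add atoms: none
Why: Fluoride-mediated Si–O cleavage (desilylation) removes the silylene and the silyl ether under mildly acidic conditions that should spare the β-hydroxy ketones and the tertiary bromide.

**Step 17**
Reactants: 24 bromo triol
Product: 25 tetracyclic hydroxy enone (4R,7S,11S,18S,26R): the target skeleton with the C4–C5–O6–C7–C26 tetrahydrofuran closed, ring A still open (C13–H, free C18–OH)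
Conditions: AgOSO2CF3, 2,6-di-tert-butyl-4-methylpyridine, CH2Cl2, −20 °C → rt
Reagents that add atoms: none
Why: Silver-assisted intramolecular Williamson-type etherification: Ag+ removes bromide from the α-keto carbon while O6 attacks C7 from the back (5-exo-tet, inversion), which gives the C7 configuration of the target.

**Step 18**
Reactants: 25 tetracyclic hydroxy enone
Product: 26 CNP0322161.1 (4R,7S,11R,18S,26R)
Conditions: PdCl2 (10 mol%), CuCl (10 mol%), Na2HPO4, O2 (1 atm), 1,2-dimethoxyethane, 50 °C
Reagents that add atoms: none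
Why: Wacker-type oxidative cyclisation of a β-hydroxy enone: divalent palladium activates C13=C14, the C18 hydroxyl adds to C13 (6-endo, anti-oxypalladation) and syn β-hydride elimination of H13 restores the double bond, giving the 2,3-dihydro-4H-pyran-4-one while copper and O2 reoxidise palladium.

**Compound list**

1 | S-ethyl propanethioate | CCC(=O)SCC | starting material
2 | lithium enolate of S-ethyl propanethioate | CC=C([O-])SCC.[Li+] | intermediate
3 | 1-(ethylsulfanyl)-1-[(trimethylsilyl)oxy]prop-1-ene (double-bond isomers, geometry of no consequence) | CC=C(SCC)O[Si](C)(C)C | intermediate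
4 | 2,2-dimethyl-5-(propan-2-ylidene)-1,3-dioxane-4,6-dione | CC(C)=C1C(=O)OC(C)(C)OC1=O | starting material
5 | S-ethyl 3-(2,2-dimethyl-4,6-dioxo-1,3-dioxan-5-yl)-2,3-dimethylbutanethioate (racemic) | CCSC(=O)C(C)C(C)(C)C1C(=O)OC(C)(C)OC1=O | intermediate
6 | 5-(ethylsulfanyl)-3,3,4-trimethyl-5-oxopentanoic acid (racemic) | CCSC(=O)C(C)C(C)(C)CC(=O)O | intermediate
7 | (4S)-4-benzyl-1,3-oxazolidin-2-one | O=C1N[C@@H](Cc2ccccc2)CO1 | starting material
8 | mixed pivalic anhydride of 6 | CCSC(=O)C(C)C(C)(C)CC(=O)OC(=O)C(C)(C)C | intermediate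
9 | (4S)-4-benzyl-3-[5-(ethylsulfanyl)-3,3,4-trimethyl-5-oxopentanoyl]-1,3-oxazolidin-2-one (epimers at the methyl-bearing CH) | CCSC(=O)C(C)C(C)(C)CC(=O)N1[C@@H](Cc2ccccc2)COC1=O | intermediate
10 | (Z)-chlorotitanium enolate of 9 | CCSC(=O)C(C)C(C)(C)/C=C(\O[Ti](Cl)(Cl)Cl)N1[C@@H](Cc2ccccc2)COC1=O | intermediate
11 | (4S)-4-benzyl-3-[(2R)-2-[(benzyloxy)methyl]-5-(ethylsulfanyl)-3,3,4-trimethyl-5-oxopentanoyl]-1,3-oxazolidin-2-one (epimers at chain C4) | CCSC(=O)C(C)C(C)(C)[C@H](COCc1ccccc1)C(=O)N1[C@@H](Cc2ccccc2)COC1=O | intermediate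
12 | (4S)-4-benzyl-3-[(2R)-2-[(benzyloxy)methyl]-3,3,4-trimethyl-5-oxoheptanoyl]-1,3-oxazolidin-2-one (epimers at chain C4) | CCC(=O)C(C)C(C)(C)[C@H](COCc1ccccc1)C(=O)N1[C@@H](Cc2ccccc2)COC1=O | intermediate
13 | (6R)-6-[(benzyloxy)methyl]-2,4,5,5-tetramethylcyclohexane-1,3-dione (enolised; ring C2 and C4 not defined) | CC1C(=O)C(C)C(C)(C)[C@H](COCc2ccccc2)C1=O | intermediate
14 | (6R)-6-(hydroxymethyl)-2,4,5,5-tetramethylcyclohexane-1,3-dione (enolised; ring C2 and C4 not defined) | CC1C(=O)C(C)C(C)(C)[C@H](CO)C1=O | intermediate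
15 | (4aR)-2,2-di-tert-butyl-5,5,6,8-tetramethyl-4a,5,6,7-tetrahydro-4H-1,3,2-benzodioxasilin-7-one (C6 epimers) | CC1(C)[C@@H]2CO[Si](C(C)(C)C)(C(C)(C)C)OC2=C(C)C(=O)C1C | intermediate
16 | lithium dienolate of 15 (C9–O–Li, C9=C11) | CC1(C)[C@@H]2CO[Si](C(C)(C)C)(C(C)(C)C)OC2=C(C)C([O-])=C1C.[Li+] | intermediate
17 | (4aR)-2,2-di-tert-butyl-5,5,6,8-tetramethyl-7-[(trimethylsilyl)oxy]-4a,5-dihydro-4H-1,3,2-benzodioxasiline | CC1(C)[C@@H]2CO[Si](C(C)(C)C)(C(C)(C)C)OC2=C(C)C(O[Si](C)(C)C)=C1C | intermediate
18 | ethyl (3S)-3-hydroxy-3-phenylpropanoate | CCOC(=O)C[C@H](O)c1ccccc1 | starting material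
19 | ethyl (3S)-3-[(tert-butyldimethylsilyl)oxy]-3-phenylpropanoate | CCOC(=O)C[C@H](O[Si](C)(C)C(C)(C)C)c1ccccc1 | intermediate
20 | (3S)-3-[(tert-butyldimethylsilyl)oxy]-N-methoxy-N-methyl-3-phenylpropanamide | CON(C)C(=O)C[C@H](O[Si](C)(C)C(C)(C)C)c1ccccc1 | intermediate
21 | (5S)-5-[(tert-butyldimethylsilyl)oxy]-5-phenylpent-1-yn-3-one | C#CC(=O)C[C@H](O[Si](C)(C)C(C)(C)C)c1ccccc1 | intermediate
22 | silylene-bridged bicyclo[2.2.2]octa-2,5-diene adduct (4R,11S,18S,26S) | CC1(C)[C@@H]2CO[Si](C(C)(C)C)(C(C)(C)C)O[C@]23C(C)=C(O[Si](C)(C)C)[C@@]1(C)C=C3C(=O)C[C@H](O[Si](C)(C)C(C)(C)C)c1ccccc1 | intermediate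
23 | C7-bromo C9-ketone (4R,7R,11S,18S,26R), bromine anti to O6 | CC1(C)[C@@H]2CO[Si](C(C)(C)C)(C(C)(C)C)O[C@]23[C@@](C)(Br)C(=O)[C@@]1(C)C=C3C(=O)C[C@H](O[Si](C)(C)C(C)(C)C)c1ccccc1 | intermediate
24 | bromo triol (4R,7R,11S,18S,26R) | CC1(C)[C@H](CO)[C@]2(O)[C@@](C)(Br)C(=O)[C@@]1(C)C=C2C(=O)C[C@H](O)c1ccccc1 | intermediate
25 | tetracyclic hydroxy enone (4R,7S,11S,18S,26R), ring A open | CC1(C)[C@@H]2CO[C@]3(C)C(=O)[C@@]1(C)C=C(C(=O)C[C@H](O)c1ccccc1)[C@]23O | intermediate
26 | CNP0322161.1 (4R,7S,11R,18S,26R) | CC1(C)[C@@H]2CO[C@]3(C)C(=O)[C@@]1(C)C1=C(C(=O)C[C@@H](c4ccccc4)O1)[C@]23O | target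

**Step count**

Total: 18 steps. Longest linear sequence: 15 steps (steps 1–10, then 14–18); the ynone branch is 3 steps (11–13).

**Steps most likely to fail**

Step 14. The Lewis acid may strip the trimethylsilyl group once C11–C13 has formed, so that the sequence stops at the open Michael stage before C14 reaches C26. The ynone may also approach in part from the face of the C5 arm. The fallback is an anionic double Michael annulation, a known route from cross-conjugated cyclohexenone enolates to bicyclo[2.2.2]octanones. It sets out from 15: deprotonation with LiN(iPr)2 gives dienolate 16, and ynone 21 is added at −78 °C. C11 adds to C13, and the resulting allenolate adds through C14 to C26 of the regenerated enone, giving the lithium enolate of the bicyclic C9 ketone F1. Silylation in the flask with Me3SiCl brings the material back to the route at 22.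

Step 17. Bromide may leave C7 without participation of O6, and the cation may then suffer a 1,2-shift of a C26 substituent or lose a proton from C8 to give the exocyclic enone. The fallback avoids the halide and sets out from 22. HF·pyridine removes all silicon and gives the keto triol F2, which has hydrogen at C7. PhI(OAc)2 with catalytic TsOH in MeCN then oxidises the enol of the C9 ketone at C7 (trivalent-iodine α-oxygenation of a ketone) with O6 as the internal nucleophile. The route is rejoined at 25.

Step 18. Oxypalladation of the hindered, trisubstituted C13=C14 bond may be slow, and dehydration of the β-hydroxy ketone to the styryl dienone may then take over. The fallback sets out from 25. KN(SiMe3)2 (1 equiv, THF, −78 °C) forms the C18 alkoxide, which adds to C13 (6-endo oxa-Michael). The C14 enolate is trapped with PhSeBr to give the α-phenylselanyl tetrahydropyranone F3. H2O2 oxidises selenium, and syn-elimination of the selenoxide with H13, the only β-hydrogen, restores C13=C14 and gives 26.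

**Further compounds**

F1 | step 14 | lithium enolate of the bicyclic C9 ketone (double-Michael product) | CC1(C)[C@@H]2CO[Si](C(C)(C)C)(C(C)(C)C)O[C@]23C(C)=C([O-])[C@@]1(C)C=C3C(=O)C[C@H](O[Si](C)(C)C(C)(C)C)c1ccccc1.[Li+]
F2 | step 17 | keto triol with hydrogen at C7 (C7 epimers) | CC1(C)[C@H](CO)[C@]2(O)C(C)C(=O)[C@@]1(C)C=C2C(=O)C[C@H](O)c1ccccc1
F3 | step 18 | C14-phenylselanyl tetrahydropyranone (ring A closed, C13–H; cis ring fusion, configuration at C13 and C14 not decisive) | CC1(C)[C@@H]2CO[C@]3(C)C(=O)[C@@]1(C)C1C(C(=O)C[C@@H](c4ccccc4)O1)([Se]c1ccccc1)[C@]23O
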